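## The problem

CNP0289180.1 is a tricyclic C25 alcohol. Its heavy atoms are numbered here along the SMILES string: C1 is the exocyclic methylene on C2; ring A is the seven-membered ring C2–C3–C4–C5–C6–C26–C25, ring B the seven-membered ring C6–C7–C8–C9–C24–C25–C26, and ring C the cyclohexene C9–C10–C12–C13–C14–C24 with methyl C11 on C10; C15–C22 and O23 form the chain on C14. Rings A and B share the bridgeheads C6 and C25 and the one-carbon bridge C26, so the core is a bicyclo[4.4.1]undecane whose C5=C6 double bond sits at a bridgehead, and ring C is fused to ring B across C9–C24 next to a tetrasubstituted C9=C10 double bond. Four stereocentres must be set: C15 (S) can be bought; C14 (S) lies next to it but is best set by a reagent; C24 (R) is trans to C14 on ring C and can be steered by it; C25 (S) is joined to C24 by a bond that lies outside every ring until ring B exists, so it has to be created together with C24 in one ordered transition state. The molecule has four isolated alkenes of different substitution, a primary allylic alcohol and no carbonyl group, so strong acid (alkene migration, cation–olefin cyclisation), hydrogenation and harsh dissolving-metal conditions are excluded late in the route. The enabling feature is the allyl unit C5=C6–C7: its transposed isomer, with an exocyclic C6=C7 methylene and a leaving group on C5, is an ordinary 2-methylenecycloheptyl ester in an unbridged ring A. Because the partner carbon C8 is allylic to C9=C10 and can carry a sulfonyl group, ring B can be closed at C7–C8 by allylic substitution with transposition, and the bridgehead alkene then arises from the ring closure itself.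

## Retrosynthesis

**End game (no skeletal bond cut).** Target 32 comes from silyl ether 31 and this from sulfone 30. The phenylsulfonyl group on C8 is the price of a soft carbanion at that carbon; the tert-butyldiphenylsilyl ether on O23 keeps the allylic alcohol out of all organometallic and palladium steps. The forward steps must break C8–S with protonation at C8 rather than C10, and remove silicon without touching the alkenes.

**C7–C8, with allylic transposition (30 to 29).** This cut opens ring B and turns the bridged bicycle into carbonate 29, in which ring A is a plain 2-methylenecycloheptyl carbonate tied to ring C only through C24–C25. The neighbouring cuts are worse: C6–C7 or C8–C9 would need bond formation at an sp2 carbon of a strained or tetrasubstituted alkene, and C25–C26 or C24–C25 would close the ring through a stereocentre. The precursor has lost one ring, the bridging and the bridgehead alkene. The forward reaction must send the C8 carbanion to the exocyclic allyl terminus C7, not to C5.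

**C5–C6 (29 via 28 to 27).** Ring A is opened between the carbinol carbon and the alkene carbon, giving aldehyde 27 with a 2-bromoallyl group. A Nozaki–Hiyama–Kishi closure creates the hydroxyl on C5 and the exocyclic C6=C7 methylene in exactly the transposed positions the key step needs. Closing ring A at C2–C25 or C25–C26 instead would disturb C25. The configuration at C5 is irrelevant; the forward step only has to favour the seven-membered ring over intermolecular addition.

**C8–S and C10–C11 (27 via 26, 25, 24 to 23).** The allylic sulfone with its tetrasubstituted alkene is traced to the sulfinate 26 of a tertiary allylic alcohol (24, 25), which rearranges by a [2,3] shift. That alcohol comes from addition of a methyl nucleophile to the 2-methylene ketone 23. Direct allylic functionalisation of a C9=C10 alkene could not tell C8 from C11 or C12; here C8 is the methylene terminus and C11 arrives separately, so the regiochemistry is fixed by construction.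

**C1=C2 and C2–C3 (23 via 22, 21 to 18 and 17).** The exocyclic methylene is a methylenated ketone (21 to 22), and the ketone comes from the N-methoxy-N-methylamide 18 and the Grignard reagent 20 made from bromide 19. This leaves acid 17, in which C2 is a carboxyl carbon. The forward steps must not epimerise C25, which is alpha to C2.

**C24–C25 (17 via 16, 15, 14, 13 to 7 and 12).** Acid 17 contains the retron C2(=O)–C25–C24–C9=C8 of an Ireland–Claisen rearrangement, so the bond between the two ring-linking stereocentres is cut back to the ester 13 of allylic alcohol 7 with acid 12. The obvious neighbour, conjugate addition of an ester or keto ester enolate to the ring C enone followed by alkylation and decarboxylation, would fix C24 but leave C25 to a protonation or an open transition state. The sigmatropic route sets both in one chair transition state. It asks for an E ketene acetal (15), bond formation anti to the C14 substituent, and a trigonal C10 during the shift, which is why the ketone is carried as silyl dienol ether 14.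

**C8–C9 and C22–O23 (7 via 6, 5 to 4).** The hydroxymethyl group on C9 is removed (hydroxymethylation at the alpha carbon of the enone), then the silyl group and the allylic oxygen. Oxidation is placed here because enone 4 has only one electron-rich alkene.

**C13–C14 and C9=C24 (4 via 3 to 1 and 2).** Ring C is opened to citronellal 1 and methyl vinyl ketone 2; keto aldehyde 3 is the Michael adduct. C15 is bought and C14 is set by the amine catalyst.

**Acid 12 (via 11, 10 to 8 and 9).** A malonic ester synthesis from diethyl malonate 8 and 2,3-dibromopropene 9 supplies C25, C26, C6 and C7 together with the C2 carboxyl.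

## Roads not taken

**Alternative 1:** The cut goes through C13–C14 and C9=C24. A citronellal-type aldehyde undergoes amine-catalysed Michael addition to 2 and then aldol condensation; in its fully functionalised form the silyloxy aldehyde A2 would give enone A1 directly. Its merits are real: C14 is set under catalyst control beside the purchased C15, in one operation, from cheap materials. As the step that carries a strategy it is weak, because A1 contains neither ring A nor ring B, neither C24 nor C25, and no answer to the bridgehead alkene. It also requires A2 to be made first, whereas the oxidation is easier after the annulation. This reaction does not compete with the chosen plan: it is its step 1 (1 and 2 to 4), so on ring C the two are equal. The chosen plan adds what this road lacks, a defined way from the enone to the bridged bicycle.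

**Alternative 2:** The cut removes C25–C26 and C3–C4 at once. The chloromethyl ketone A4 would release an oxyallyl cation over C25–C2–C3 that adds across the tethered 2-substituted butadiene C26=C6–C5=C4 (type 2 intramolecular (4+3) cycloaddition), giving ketone A3 with rings A and B, C25 and the bridgehead alkene in one step. In step economy this road is clearly better: no sulfone to install and remove, no separate ring A closure, and the C2 ketone of A3 is exactly where the methylene is needed. Its weak points are:
- the cation must be generated from an unsymmetrical chloro ketone beside a tetrasubstituted alkene and an allylic silyl ether;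
- the type 2 mode with a four-atom tether has little precedent, and proton loss or ene pathways compete;
- the configuration of C25 relative to C24 depends on cation geometry and tether folding, which cannot be predicted with confidence.

Against the shorter sequence the chosen plan sets ring closures of well-precedented classes and a C25 that is fixed before either ring is closed, so neither closure needs to be stereoselective.

**Alternative 3:** The cut is the C9=C10 double bond. Low-valent titanium generated from TiCl3 and Zn–Cu would couple the ring B ketone with the methyl ketone of the 1,6-diketone A6 (McMurry reaction) to close ring C and give A5, the silyl ether of the target. The tetrasubstituted alkene forms with no regiochemical question, there is no sulfone, and the end game is one deprotection; once A6 existed this closure would be at least as reliable as steps 16 to 20 of the chosen route. Its weakness lies upstream: A6 already holds the bridged bicycle with its bridgehead alkene and the C14/C24/C25 triad, with C14 in an open chain and C24 epimerisable next to the C9 ketone. The hard problems are moved, not solved, and the citronellal annulation can no longer supply ring C. The chosen plan offers a concrete route to the bicycle itself and pays for it with the sulfone detour.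

Key step: step 19

Remark on the chemistry: C5 (in 28, 29), C8 (in 30) and C10 (in 24 to 26) are left undefined, since each later becomes a trigonal or methylene carbon. O23 is protected as a tert-butyldiphenylsilyl ether so that two more labile silyl groups can be removed beside it.

## Route

Step 1
Reactants: 1 (S)-citronellal; 2 methyl vinyl ketone
Product: 4 (4S)-4-[(2S)-6-methylhept-5-en-2-yl]cyclohex-2-en-1-one, via keto aldehyde 3 (not isolated)
Conditions: (S)-2-[diphenyl(trimethylsilyloxy)methyl]pyrrolidine (5 mol %), ethyl 3,4-dihydroxybenzoate (20 mol %), neat, 4 °C; then LiOH, i-PrOH, rt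
Reagents that add atoms: none
Why: Enamine-catalysed Michael addition followed by intramolecular aldol condensation (an organocatalytic Robinson-type annulation); the (S)-configured diarylprolinol ether shields one face of the E-enamine so that C13 is attached to C14 with 14S under catalyst control beside the purchased C15 centre, and the methyl ketone carbon C9 then condenses onto the aldehyde carbon C24 under hydroxide mild enough not to epimerise C14.

Step 2
Reactants: 4 (4S)-4-[(2S)-6-methylhept-5-en-2-yl]cyclohex-2-en-1-one
Product: 5 (4S)-4-[(2S,5E)-7-hydroxy-6-methylhept-5-en-2-yl]cyclohex-2-en-1-one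
Conditions: SeO2 (cat.), t-BuOOH, salicylic acid (cat.), CH2Cl2, rt
Reagents that add atoms: tert-butyl hydroperoxide, CC(C)(C)OO (terminal oxidant; the oxygen is passed on by catalytic selenium dioxide, O=[Se]=O)
Why: Selenium dioxide allylic oxidation (ene reaction then [2,3]-sigmatropic shift) is selective for the electron-rich trisubstituted alkene and for its methyl group trans to the chain, giving the E allylic alcohol; the electron-poor enone double bond does not react.

Step 3
Reactants: 5 (4S)-4-[(2S,5E)-7-hydroxy-6-methylhept-5-en-2-yl]cyclohex-2-en-1-one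
Product: 6 tert-butyldiphenylsilyl ether of 5
Conditions: t-BuPh2SiCl, imidazole, CH2Cl2, rt
Reagents that add atoms: tert-butyl(chloro)diphenylsilane, CC(C)(C)[Si](Cl)(c1ccccc1)c1ccccc1
Why: Standard silylation of a primary allylic alcohol; the bulky, acid-resistant silyl group is chosen so that it outlasts the later removal of two more labile silyl groups.

Step 4
Reactants: 6 tert-butyldiphenylsilyl ether of 5
Product: 7 2-(hydroxymethyl) enone
Conditions: aq. CH2O (37 %), DMAP (0.3 equiv), THF/H2O, rt
Reagents that add atoms: formaldehyde, C=O
Why: Morita–Baylis–Hillman reaction: the amine adds reversibly to C24, the resulting C9 enolate attacks formaldehyde and loss of the amine returns the enone, now carrying C8 as a hydroxymethyl group; no base strong enough to deprotonate C14 is present.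

Step 5
Reactants: 8 diethyl malonate; 9 2,3-dibromopropene
Product: 10 diethyl 2-(2-bromoprop-2-en-1-yl)propanedioate
Conditions: NaOEt, EtOH, excess 8, reflux
Reagents that add atoms: none
Why: Malonic ester alkylation; the allylic bromide of 9 is displaced (SN2) while the alkenyl bromide is inert, and excess malonate suppresses dialkylation.

Step 6
Reactants: 10 diethyl 2-(2-bromoprop-2-en-1-yl)propanedioate
Product: 12 4-bromopent-4-enoic acid, via malonic diacid 11 (not isolated)
Conditions: KOH, EtOH/H2O, reflux; aq. HCl; then neat, 140 °C
Reagents that add atoms: potassium hydroxide, [K+].[OH-]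
Why: Saponification and thermal decarboxylation of the substituted malonic acid (malonic ester synthesis); the alkenyl bromide is not eliminated by aqueous hydroxide.

Step 7
Reactants: 7 2-(hydroxymethyl) enone; 12 4-bromopent-4-enoic acid
Product: 13 4-bromopent-4-enoate ester of 7
Conditions: DCC, DMAP (cat.), CH2Cl2, 0 °C → rt
Reagents that add atoms: none
Why: Carbodiimide esterification (Steglich conditions) of the only hydroxyl group of 7.

Step 8
Reactants: 13 4-bromopent-4-enoate ester of 7
Product: 14 triisopropylsilyl dienol ether of 13
Conditions: i-Pr3SiOTf, Et3N, CH2Cl2, −78 → 0 °C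
Reagents that add atoms: triisopropylsilyl trifluoromethanesulfonate, CC(C)[Si](OS(=O)(=O)C(F)(F)F)(C(C)C)C(C)C
Why: Soft enolisation of the enone with silyl triflate and amine removes an α′ proton at C12 and gives the cross-conjugated 2-silyloxy diene; this protects the C10 carbonyl from the amide base of step 9 and keeps C10 trigonal, so that no axial substituent at C10 interferes with bond formation at C24; the ester is not enolised under these conditions.

Step 9
Reactants: 14 triisopropylsilyl dienol ether of 13
Product: 17 (14S,15S,24R,25S)-Claisen acid, via silyl ketene acetal 15 (not isolated), via trimethylsilyl ester 16 (not isolated)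
Conditions: LiN(i-Pr)2, THF, −78 °C; Me3SiCl, Et3N, −78 → 60 °C; aq. citric acid (pH 4), 0 °C
Reagents that add atoms: none
Why: Ireland–Claisen rearrangement: kinetic deprotonation in THF gives the E silyl ketene acetal 15 (C26 cis to the allylic oxygen), which rearranges through a chair transition state on the face of the C9=C24 double bond opposite the C14 substituent. Facial choice sets C24 (R, trans to C14) and the ketene acetal geometry sets C25 (S) in the same event, while the double bond moves to the exocyclic C9=C8 position; hydrolysis of silyl ester 16 on work-up gives the acid.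

Step 10
Reactants: 17 (14S,15S,24R,25S)-Claisen acid
Product: 18 N-methoxy-N-methylamide of 17
Conditions: MeNH(OMe)·HCl, EDC·HCl, HOBt (cat.), N-methylmorpholine, CH2Cl2, 0 °C → rt
Reagents that add atoms: N,O-dimethylhydroxylamine hydrochloride, CNOC.Cl
Why: Carbodiimide amidation to the N-methoxy-N-methylamide; hydroxybenzotriazole activation at 0 °C avoids epimerisation at C25, and the buffered conditions leave the silyl dienol ether intact.

Step 11
Reactants: 18 N-methoxy-N-methylamide of 17; 19 (3-bromopropoxy)(tert-butyl)dimethylsilane
Product: 21 C2 ketone, via Grignard reagent 20 (not isolated)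
Conditions: 19, Mg, THF, rt; then 18, THF, 0 °C; aq. NH4Cl
Reagents that add atoms: none
Why: Weinreb ketone synthesis: Grignard reagent 20 adds once to the amide and the chelated adduct collapses to the ketone only on work-up, so C25 is never exposed to base as an enolisable ketone; alkenyl bromide and silyl ethers are inert to an alkylmagnesium halide at 0 °C.

Step 12
Reactants: 21 C2 ketone
Product: 22 C2 methylene compound
Conditions: Cp2Ti(CH2)(Cl)AlMe2 (Tebbe reagent), pyridine, THF/toluene, −40 → 0 °C; aq. NaOH
Reagents that add atoms: Tebbe reagent, Cp2Ti(μ-CH2)(μ-Cl)AlMe2, C[Al-]1(C)C[Ti](C2C=CC=C2)(C2C=CC=C2)[Cl+]1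
Why: Tebbe methylenation: the titanium methylidene converts the hindered, enolisable ketone into the 1,1-disubstituted alkene C2=C1 without basic conditions, so C25 keeps its configuration.

Step 13
Reactants: 22 C2 methylene compound
Product: 23 2-methylene ketone alcohol
Conditions: HF·pyridine, pyridine, THF, 0 °C
Reagents that add atoms: none
Why: Fluoride-assisted cleavage of the silyl enol ether and of the primary tert-butyldimethylsilyl ether, both much faster than cleavage of the tert-butyldiphenylsilyl ether; the dienol is protonated at C12 and gives the conjugated 2-methylene ketone.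

Step 14
Reactants: 23 2-methylene ketone alcohol
Product: 24 tertiary allylic alcohol (diol)
Conditions: MeLi, CeCl3, THF, −78 °C; aq. NH4Cl
Reagents that add atoms: methyllithium, [Li]C
Why: 1,2-Addition of the organocerium reagent formed from MeLi and CeCl3 to the enone carbonyl; the low basicity and oxophilicity of the cerium reagent suppress conjugate addition at C8 and enolisation, and the configuration at the new carbinol C10 is irrelevant because C10 becomes trigonal in step 16.

Step 15
Reactants: 24 tertiary allylic alcohol (diol)
Product: 25 hydroxy aldehyde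
Conditions: Dess–Martin periodinane, pyridine, CH2Cl2, 0 °C → rt
Reagents that add atoms: none
Why: Dess–Martin oxidation of the primary alcohol to the aldehyde; the tertiary allylic alcohol has no carbinol hydrogen and is left untouched under pyridine buffering.

Step 16
Reactants: 25 hydroxy aldehyde
Product: 27 allylic sulfone aldehyde, via allylic benzenesulfinate 26 (not isolated)
Conditions: PhS(O)Cl, Et3N, DMAP (cat.), CH2Cl2, −78 °C → rt; then MeCN, 50 °C
Reagents that add atoms: benzenesulfinyl chloride, O=S(Cl)c1ccccc1
Why: Sulfinylation of the tertiary allylic alcohol and [2,3]-sigmatropic sulfinate-to-sulfone rearrangement of 26: sulfur bonds to the terminal carbon C8 and the double bond moves into ring C as the tetrasubstituted C9=C10 alkene. The regiochemistry is unambiguous because only C8 is an alkene terminus, C11 having arrived as the methyl group.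

Step 17
Reactants: 27 allylic sulfone aldehyde
Product: 28 ring A allylic alcohol
Conditions: CrCl2 (10 equiv), NiCl2 (5 mol %), DMSO/THF, rt → 50 °C, 0.005 M
Reagents that add atoms: none
Why: Nozaki–Hiyama–Kishi reaction: nickel inserts into the C6–Br bond, transmetalation to chromium gives an alkenylchromium species that adds chemoselectively to the C5 aldehyde, and high dilution favours closure of the seven-membered ring A; sulfone, silyl ether and alkenes are inert to CrCl2, and the configuration at C5 does not matter.

Step 18
Reactants: 28 ring A allylic alcohol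
Product: 29 methyl carbonate of 28
Conditions: ClCO2Me, pyridine, DMAP (cat.), CH2Cl2, 0 °C
Reagents that add atoms: methyl chloroformate, COC(=O)Cl
Why: Acylation of the secondary allylic alcohol with a chloroformate under pyridine catalysis; the sulfone α-protons are not removed by pyridine.

Step 19
Reactants: 29 methyl carbonate of 28
Product: 30 tricyclic C8 sulfone
Conditions: Pd(PPh3)4 (10 mol %), THF, 65 °C, slow addition (final 0.002 M)
Reagents that add atoms: none
Why: Intramolecular Tsuji–Trost allylic alkylation. Zerovalent palladium ionises the C5 carbonate with inversion to a cationic η3-allyl complex over C5–C6–C7; the leaving group loses CO2 and the methoxide so formed deprotonates C8, which is acidified by the phenylsulfonyl group and the C9=C10 double bond. The sulfonyl carbanion attacks the allyl ligand on the face opposite palladium at the primary terminus C7, forms C7–C8 and leaves the double bond at C5=C6, so the bridgehead alkene appears by allylic transposition. The closest known reaction type is the palladium-catalysed cyclisation of ω-sulfonyl allylic carbonates and acetates to medium and large carbocycles. Ring B closes as a seven-membered ring in an endo sense with respect to the allyl unit, its central carbon C6 and the attacked terminus C7 both ending inside the new ring. The only new stereocentre is C8, which is not controlled and is erased in step 20; C14, C15, C24 and C25 are untouched. The step needs regioselectivity for C7 over C5: C7 is an unsubstituted CH2 terminus whereas attack at C5 would occur at a secondary ring carbon and build a bicyclo[3.3.2]decane, and because the η3 complex can switch faces through its η1 form at C7, both C5 epimers of 29 reach the complex that has palladium anti to the tether. High dilution suppresses intermolecular alkylation.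

Step 20
Reactants: 30 tricyclic C8 sulfone
Product: 31 tert-butyldiphenylsilyl ether of the target
Conditions: Na/Hg (6 %), Na2HPO4, MeOH/THF, −20 °C
Reagents that add atoms: none
Why: Reductive desulfonylation by electron transfer from sodium amalgam (Na/Hg): the C8–S bond breaks and the allyl anion is protonated at the less substituted terminus C8 by the phosphate-buffered methanol, which retains the tetrasubstituted C9=C10 double bond; silyl ether and isolated alkenes are not reduced.

Step 21
Reactants: 31 tert-butyldiphenylsilyl ether of the target
Product: 32 CNP0289180.1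
Conditions: Bu4NF, THF, 0 °C → rt
Reagents that add atoms: none
Why: Fluoride cleavage of the silyl ether liberates the primary allylic alcohol under conditions that do not affect the four alkenes.

## Compound list

In the names, SC stands for the chain (2S,5E)-7-{[tert-butyl(diphenyl)silyl]oxy}-6-methylhept-5-en-2-yl (C15–C22, O23 silylated); locants such as C24 refer to the numbering defined above.

1 | (S)-citronellal, (3S)-3,7-dimethyloct-6-enal | O=CC[C@@H](C)CCC=C(C)C | starting material
2 | methyl vinyl ketone, but-3-en-2-one | CC(=O)C=C | starting material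
3 | (2S,3S)-3,7-dimethyl-2-(3-oxobutyl)oct-6-enal | O=C[C@@H](CCC(C)=O)[C@@H](C)CCC=C(C)C | intermediate
4 | (4S)-4-[(2S)-6-methylhept-5-en-2-yl]cyclohex-2-en-1-one | O=C1CC[C@@H]([C@@H](C)CCC=C(C)C)C=C1 | intermediate
5 | (4S)-4-[(2S,5E)-7-hydroxy-6-methylhept-5-en-2-yl]cyclohex-2-en-1-one | O=C1CC[C@@H]([C@@H](C)CC/C=C(\C)CO)C=C1 | intermediate
6 | (4S)-4-SC-cyclohex-2-en-1-one | O=C1CC[C@@H]([C@@H](C)CC/C=C(\C)CO[Si](c2ccccc2)(c2ccccc2)C(C)(C)C)C=C1 | intermediate
7 | (4S)-2-(hydroxymethyl)-4-SC-cyclohex-2-en-1-one | O=C1CC[C@@H]([C@@H](C)CC/C=C(\C)CO[Si](c2ccccc2)(c2ccccc2)C(C)(C)C)C=C1CO | intermediate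
8 | diethyl malonate | CCOC(=O)CC(=O)OCC | starting material
9 | 2,3-dibromopropene | C=C(Br)CBr | starting material
10 | diethyl 2-(2-bromoprop-2-en-1-yl)propanedioate | CCOC(=O)C(CC(Br)=C)C(=O)OCC | intermediate
11 | 2-(2-bromoprop-2-en-1-yl)propanedioic acid | OC(=O)C(CC(Br)=C)C(=O)O | intermediate
12 | 4-bromopent-4-enoic acid | OC(=O)CCC(Br)=C | intermediate
13 | [(3S)-6-oxo-3-SC-cyclohex-1-en-1-yl]methyl 4-bromopent-4-enoate | O=C1CC[C@@H]([C@@H](C)CC/C=C(\C)CO[Si](c2ccccc2)(c2ccccc2)C(C)(C)C)C=C1COC(=O)CCC(Br)=C | intermediate
14 | [(3S)-3-SC-6-{[tri(propan-2-yl)silyl]oxy}cyclohexa-1,5-dien-1-yl]methyl 4-bromopent-4-enoate | CC(C)[Si](C(C)C)(C(C)C)OC1=CC[C@@H]([C@@H](C)CC/C=C(\C)CO[Si](c2ccccc2)(c2ccccc2)C(C)(C)C)C=C1COC(=O)CCC(Br)=C | intermediate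
15 | E trimethylsilyl ketene acetal of 14 (C26 and the allylic oxygen cis on C25=C2) | CC(C)[Si](C(C)C)(C(C)C)OC1=CC[C@@H]([C@@H](C)CC/C=C(\C)CO[Si](c2ccccc2)(c2ccccc2)C(C)(C)C)C=C1CO/C(O[Si](C)(C)C)=C\CC(Br)=C | intermediate
16 | trimethylsilyl ester of acid 17 | CC(C)[Si](C(C)C)(C(C)C)OC1=CC[C@@H]([C@@H](C)CC/C=C(\C)CO[Si](c2ccccc2)(c2ccccc2)C(C)(C)C)[C@H]([C@H](CC(Br)=C)C(=O)O[Si](C)(C)C)C1=C | intermediate
17 | (2S)-4-bromo-2-[(1R,6S)-2-methylidene-6-SC-3-{[tri(propan-2-yl)silyl]oxy}cyclohex-3-en-1-yl]pent-4-enoic acid (14S,15S,24R,25S) | CC(C)[Si](C(C)C)(C(C)C)OC1=CC[C@@H]([C@@H](C)CC/C=C(\C)CO[Si](c2ccccc2)(c2ccccc2)C(C)(C)C)[C@H]([C@H](CC(Br)=C)C(=O)O)C1=C | intermediate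
18 | (2S)-4-bromo-N-methoxy-N-methyl-2-[ring C unit as in 17]pent-4-enamide | CC(C)[Si](C(C)C)(C(C)C)OC1=CC[C@@H]([C@@H](C)CC/C=C(\C)CO[Si](c2ccccc2)(c2ccccc2)C(C)(C)C)[C@H]([C@H](CC(Br)=C)C(=O)N(C)OC)C1=C | intermediate
19 | (3-bromopropoxy)(tert-butyl)dimethylsilane | BrCCCO[Si](C)(C)C(C)(C)C | starting material
20 | {3-[(tert-butyldimethylsilyl)oxy]propyl}magnesium bromide | Br[Mg]CCCO[Si](C)(C)C(C)(C)C | intermediate
21 | (5S)-7-bromo-1-{[tert-butyl(dimethyl)silyl]oxy}-5-[ring C unit as in 17]oct-7-en-4-one (14S,15S,24R,25S) | CC(C)[Si](C(C)C)(C(C)C)OC1=CC[C@@H]([C@@H](C)CC/C=C(\C)CO[Si](c2ccccc2)(c2ccccc2)C(C)(C)C)[C@H]([C@H](CC(Br)=C)C(=O)CCCO[Si](C)(C)C(C)(C)C)C1=C | intermediate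
22 | 21 with C2=O replaced by C2=CH2: ring C unit as in 17 bearing on C24 a (4S)-2-bromo-8-{[tert-butyl(dimethyl)silyl]oxy}-5-methylideneoct-1-en-4-yl group (14S,15S,24R,25S) | CC(C)[Si](C(C)C)(C(C)C)OC1=CC[C@@H]([C@@H](C)CC/C=C(\C)CO[Si](c2ccccc2)(c2ccccc2)C(C)(C)C)[C@H]([C@H](CC(Br)=C)C(=C)CCCO[Si](C)(C)C(C)(C)C)C1=C | intermediate
23 | (3R,4S)-3-[(4S)-2-bromo-8-hydroxy-5-methylideneoct-1-en-4-yl]-2-methylidene-4-SC-cyclohexan-1-one | O=C1CC[C@@H]([C@@H](C)CC/C=C(\C)CO[Si](c2ccccc2)(c2ccccc2)C(C)(C)C)[C@H]([C@H](CC(Br)=C)C(=C)CCCO)C1=C | intermediate
24 | (3R,4S)-3-[(4S)-2-bromo-8-hydroxy-5-methylideneoct-1-en-4-yl]-1-methyl-2-methylidene-4-SC-cyclohexan-1-ol (C10 epimers) | CC1(O)CC[C@@H]([C@@H](C)CC/C=C(\C)CO[Si](c2ccccc2)(c2ccccc2)C(C)(C)C)[C@H]([C@H](CC(Br)=C)C(=C)CCCO)C1=C | intermediate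
25 | (5S)-7-bromo-5-[(1R,6S)-3-hydroxy-3-methyl-2-methylidene-6-SC-cyclohexyl]-4-methylideneoct-7-enal (C10 epimers) | CC1(O)CC[C@@H]([C@@H](C)CC/C=C(\C)CO[Si](c2ccccc2)(c2ccccc2)C(C)(C)C)[C@H]([C@H](CC(Br)=C)C(=C)CCC=O)C1=C | intermediate
26 | benzenesulfinate ester of the tertiary alcohol of 25 | CC1(OS(=O)c2ccccc2)CC[C@@H]([C@@H](C)CC/C=C(\C)CO[Si](c2ccccc2)(c2ccccc2)C(C)(C)C)[C@H]([C@H](CC(Br)=C)C(=C)CCC=O)C1=C | intermediate
27 | (5S)-7-bromo-5-[(1R,6S)-3-methyl-2-[(phenylsulfonyl)methyl]-6-SC-cyclohex-2-en-1-yl]-4-methylideneoct-7-enal | O=CCCC(=C)[C@@H](CC(Br)=C)[C@H]1[C@H]([C@@H](C)CC/C=C(\C)CO[Si](c2ccccc2)(c2ccccc2)C(C)(C)C)CCC(C)=C1CS(=O)(=O)c1ccccc1 | intermediate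
28 | (4S)-2,5-dimethylidene-4-[(1R,6S)-3-methyl-2-[(phenylsulfonyl)methyl]-6-SC-cyclohex-2-en-1-yl]cycloheptan-1-ol (C5 epimers) | C=C1CCC(O)C(=C)C[C@H]1[C@H]2[C@H]([C@@H](C)CC/C=C(\C)CO[Si](c3ccccc3)(c3ccccc3)C(C)(C)C)CCC(C)=C2CS(=O)(=O)c2ccccc2 | intermediate
29 | methyl carbonate of 28 (carbonate on C5, C5 epimers) | C=C1CCC(OC(=O)OC)C(=C)C[C@H]1[C@H]2[C@H]([C@@H](C)CC/C=C(\C)CO[Si](c3ccccc3)(c3ccccc3)C(C)(C)C)CCC(C)=C2CS(=O)(=O)c2ccccc2 | intermediate
30 | target skeleton with O23 as tert-butyldiphenylsilyl ether and a phenylsulfonyl group on C8 (14S,15S,24R,25S; C8 epimers) | C=C1CCC=C2CC(S(=O)(=O)c4ccccc4)C3=C(C)CC[C@@H]([C@@H](C)CC/C=C(\C)CO[Si](c5ccccc5)(c5ccccc5)C(C)(C)C)[C@@H]3[C@@H]1C2 | intermediate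
31 | tert-butyldiphenylsilyl ether of the target (14S,15S,24R,25S) | C=C1CCC=C2CCC3=C(C)CC[C@@H]([C@@H](C)CC/C=C(\C)CO[Si](c4ccccc4)(c4ccccc4)C(C)(C)C)[C@@H]3[C@@H]1C2 | intermediate
32 | CNP0289180.1 (14S,15S,24R,25S; 19E) | C=C1CCC=C2CCC3=C(C)CC[C@@H]([C@@H](C)CC/C=C(\C)CO)[C@@H]3[C@@H]1C2 | target

## Step count and least certain steps

Total: 21 steps. Longest linear sequence: 19 steps (steps 1 to 4 and 7 to 21, from 1); steps 5 and 6 form a two-step branch to acid 12.

**Step 19 (key step).** The most likely failures are bond formation at the ring terminus C5 instead of C7, and slow deprotonation of the sulfone, which would let β-hydride loss from the allyl complex (diene formation) or capture by methoxide take over. Both allyl termini lead to seven-membered rings, and the acidity margin between the allylic sulfone and methanol is only moderate in THF. Fallback, from 28 back to 30: thionyl chloride in ether at 0 °C converts the alcohol with allylic transposition (SNi′) into the primary allylic chloride F1, in which C5=C6 is already endocyclic in the unbridged ring A. KN(SiMe3)2 in THF at −78 °C under high dilution then deprotonates C8, and the carbanion displaces chloride directly at C7 to give 30. The same bond and ring are formed, with the regiochemistry set by the position of the leaving group.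

**Step 9.** The most likely failure is erosion of the C25 configuration through incomplete E selectivity in the enolisation or a competing boat transition state. Slow bond formation at the hindered ring carbon C24 could also leave the ketene acetal time to decompose. Fallback, from 7 back to 17:
- acetylation (Ac2O, pyridine) gives the acetate F2, and i-Pr3SiOTf/Et3N gives its silyl dienol ether F3;
- Ireland–Claisen rearrangement of F3 (LiN(i-Pr)2, Me3SiCl) gives the ring C acetic acid F4, where only the facial selectivity at C24 is needed;
- activation with pivaloyl chloride and coupling with lithiated (S)-4-benzyloxazolidin-2-one gives the imide F5;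
- NaN(SiMe3)2 and then 9 at −78 °C give the alkylated imide F6, the auxiliary shielding one enolate face so that C25 is S;
- LiOH/H2O2 removes the auxiliary and gives 17.

**Step 17.** The most likely failure is slow insertion of nickel into the 1,1-disubstituted alkenyl bromide, so that the aldehyde is consumed by reduction, pinacol coupling or intermolecular addition before the seven-membered ring closes. Fallback, from 22 back to 28: copper-catalysed halogen exchange (CuI, NaI, trans-N,N′-dimethylcyclohexane-1,2-diamine, dioxane, 110 °C) gives the alkenyl iodide F7. The operations of steps 13 to 16 then lead through the iodo 2-methylene ketone F8, the iodo diol F9 and the iodo hydroxy aldehyde F10 to the iodo sulfone aldehyde F11. F11 closes under the same CrCl2/NiCl2 conditions at room temperature to 28.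

**Step 4.** The most likely failure is slow conjugate addition of the amine to the β-carbon C24, which is flanked by the branched C14 substituent, so that formaldehyde oligomerisation and slow conversion dominate. Fallback, from 6 back to 7: α-iodination of the enone (I2, pyridine, CH2Cl2) gives the 2-iodo enone F12, and Stille coupling with (tributylstannyl)methanol (Pd(PPh3)4, dioxane, 80 °C) installs the hydroxymethyl group to give 7.

**Step 20.** The most likely failure is protonation of the intermediate allyl anion at C10 instead of C8, which would move the double bond out of ring C to C8=C9. Fallback, from 30 back to 31 with no new intermediate: palladium-catalysed hydride transfer (PdCl2(dppp), LiBHEt3, THF, 0 °C) replaces electron transfer by an allylpalladium hydride, which delivers hydrogen to the less substituted allyl terminus C8.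

## Further compounds

F1 | step 19 | primary allylic chloride: 28 with C5–OH/C6=C7 replaced by C5=C6 and C7H2Cl (14S,15S,24R,25S) | C=C1CCC=C(CCl)C[C@H]1[C@H]2[C@H]([C@@H](C)CC/C=C(\C)CO[Si](c3ccccc3)(c3ccccc3)C(C)(C)C)CCC(C)=C2CS(=O)(=O)c2ccccc2
F2 | step 9 | acetate of 7, [(3S)-6-oxo-3-SC-cyclohex-1-en-1-yl]methyl acetate | O=C1CC[C@@H]([C@@H](C)CC/C=C(\C)CO[Si](c2ccccc2)(c2ccccc2)C(C)(C)C)C=C1COC(C)=O
F3 | step 9 | triisopropylsilyl dienol ether of F2 | CC(C)[Si](C(C)C)(C(C)C)OC1=CC[C@@H]([C@@H](C)CC/C=C(\C)CO[Si](c2ccccc2)(c2ccccc2)C(C)(C)C)C=C1COC(C)=O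
F4 | step 9 | ring C acetic acid: 17 without the 2-bromoallyl group (C24 configured as in 17, C25 a CH2 group) | CC(C)[Si](C(C)C)(C(C)C)OC1=CC[C@@H]([C@@H](C)CC/C=C(\C)CO[Si](c2ccccc2)(c2ccccc2)C(C)(C)C)[C@H](CC(=O)O)C1=C
F5 | step 9 | N-acyl derivative of F4 with (4S)-4-benzyl-1,3-oxazolidin-2-one | CC(C)[Si](C(C)C)(C(C)C)OC1=CC[C@@H]([C@@H](C)CC/C=C(\C)CO[Si](c2ccccc2)(c2ccccc2)C(C)(C)C)[C@H](CC(=O)N3[C@@H](Cc4ccccc4)COC3=O)C1=C
F6 | step 9 | F5 alkylated at C25 with the 2-bromoallyl group (24R,25S) | CC(C)[Si](C(C)C)(C(C)C)OC1=CC[C@@H]([C@@H](C)CC/C=C(\C)CO[Si](c2ccccc2)(c2ccccc2)C(C)(C)C)[C@H]([C@H](CC(Br)=C)C(=O)N3[C@@H](Cc4ccccc4)COC3=O)C1=C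
F7 | step 17 | alkenyl iodide analogue of 22 | CC(C)[Si](C(C)C)(C(C)C)OC1=CC[C@@H]([C@@H](C)CC/C=C(\C)CO[Si](c2ccccc2)(c2ccccc2)C(C)(C)C)[C@H]([C@H](CC(I)=C)C(=C)CCCO[Si](C)(C)C(C)(C)C)C1=C
F8 | step 17 | alkenyl iodide analogue of 23 | O=C1CC[C@@H]([C@@H](C)CC/C=C(\C)CO[Si](c2ccccc2)(c2ccccc2)C(C)(C)C)[C@H]([C@H](CC(I)=C)C(=C)CCCO)C1=C
F9 | step 17 | alkenyl iodide analogue of 24 (C10 epimers) | CC1(O)CC[C@@H]([C@@H](C)CC/C=C(\C)CO[Si](c2ccccc2)(c2ccccc2)C(C)(C)C)[C@H]([C@H](CC(I)=C)C(=C)CCCO)C1=C
F10 | step 17 | alkenyl iodide analogue of 25 (C10 epimers) | CC1(O)CC[C@@H]([C@@H](C)CC/C=C(\C)CO[Si](c2ccccc2)(c2ccccc2)C(C)(C)C)[C@H]([C@H](CC(I)=C)C(=C)CCC=O)C1=C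
F11 | step 17 | alkenyl iodide analogue of 27 | O=CCCC(=C)[C@@H](CC(I)=C)[C@H]1[C@H]([C@@H](C)CC/C=C(\C)CO[Si](c2ccccc2)(c2ccccc2)C(C)(C)C)CCC(C)=C1CS(=O)(=O)c1ccccc1
F12 | step 4 | (4S)-2-iodo-4-SC-cyclohex-2-en-1-one | O=C1CC[C@@H]([C@@H](C)CC/C=C(\C)CO[Si](c2ccccc2)(c2ccccc2)C(C)(C)C)C=C1I
F0 | step 20 | none | none
A1 | alternative 1 | (4S)-4-[(2S,5E)-7-{[tert-butyl(dimethyl)silyl]oxy}-6-methylhept-5-en-2-yl]cyclohex-2-en-1-one | O=C1CC[C@@H]([C@@H](C)CC/C=C(\C)CO[Si](C)(C)C(C)(C)C)C=C1
A2 | alternative 1 | (3S,6E)-8-{[tert-butyl(dimethyl)silyl]oxy}-3,7-dimethyloct-6-enal | O=CC[C@@H](C)CC/C=C(\C)CO[Si](C)(C)C(C)(C)C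
A3 | alternative 2 | tricyclic C2 ketone: target skeleton with C2=O in place of C2=CH2 and O23 as tert-butyldimethylsilyl ether | O=C1CCC=C2CCC3=C(C)CC[C@@H]([C@@H](C)CC/C=C(\C)CO[Si](C)(C)C(C)(C)C)[C@@H]3[C@@H]1C2
A4 | alternative 2 | chloromethyl ketone with tethered diene: ring C carrying CH2C(=O)CH2Cl on C24 and a 3-methylidenepent-4-en-1-yl chain on C9 | ClCC(=O)C[C@H]1[C@H]([C@@H](C)CC/C=C(\C)CO[Si](C)(C)C(C)(C)C)CCC(C)=C1CCC(=C)C=C
A5 | alternative 3 | tert-butyldimethylsilyl ether of the target | C=C1CCC=C2CCC3=C(C)CC[C@@H]([C@@H](C)CC/C=C(\C)CO[Si](C)(C)C(C)(C)C)[C@@H]3[C@@H]1C2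
A6 | alternative 3 | 1,6-diketone: bicyclo[4.4.1]undecenone (C9 ketone) bearing on C24 the C14 chain with the C10 methyl ketone | C=C1CCC=C2CCC(=O)[C@@H]([C@@H]1C2)[C@@H](CCC(C)=O)[C@@H](C)CC/C=C(\C)CO[Si](C)(C)C(C)(C)C
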